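Readings and results were computed with made-up constants; noise was put on by code.

I followed G.

| flask | J | G | E | time |
|---|---|---|---|---|
| teal | 0.0800 M | 0.0880 M | 0.00240 M |  |
| red | 0.0800 M | 0.0880 M | 0.00120 M |  |
| blue | 0.0800 M | 0.260 M | 0.00240 M |  |
| grey | 0.240 M | 0.0880 M | 0.00240 M |  |
| ochre | 0.0800 M | 0.0880 M | 6.90 × 10⁻⁴ M | 8.8 h |

| run | time / h | [X] / M |
|---|---|---|
| teal run | 1.1 | 0.0056 |
| teal run | 2.2 | 0.0106 |
| teal run | 3.3 | 0.0139 |
| teal run | 4.4 | 0.0138 |
| teal run | 5.5 | 0.0148 |
| teal run | 6.6 | 0.0166 |
| teal run | 7.7 | 0.0152 |
| teal run | 8.8 | 0.0172 |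
| red run | 1.1 | 0.0036 |
| red run | 2.2 | 0.0067 |
| red run | 3.3 | 0.0074 |
| red run | 4.4 | 0.0088 |
| red run | 5.5 | 0.0088 |
| red run | 6.6 | 0.0088 |
| red run | 7.7 | 0.0088 |
| red run | 8.8 | 0.0099 |
| blue run | 1.1 | 0.0184 |
| blue run | 2.2 | 0.0260 |
| blue run | 3.3 | 0.0323 |
| blue run | 4.4 | 0.0346 |
| blue run | 5.5 | 0.0393 |
| blue run | 6.6 | 0.0389 |
| blue run | 7.7 | 0.0399 |
| blue run | 8.8 | 0.0405 |
| grey run | 1.1 | 0.0184 |
| grey run | 2.2 | 0.0280 |
| grey run | 3.3 | 0.0320 |
| grey run | 4.4 | 0.0343 |
| grey run | 5.5 | 0.0365 |
| grey run | 6.6 | 0.0370 |
| grey run | 7.7 | 0.0372 |
| grey run | 8.8 | 0.0362 |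

(scatter of a reading: 6 × 10⁻⁴ M)

- reaction order in [E] at the outset, round the charge of the teal run, defined at two percent of the J turned into X
- reaction order in [J] at the outset, round the charge of the teal run, defined at two percent of the J turned into X (one fixed amount of X, the same in the runs compared)
- X in the ochre run at 8.8 h, as a share of the J charged
- which of these the readings show (the second partner is lost by itself / a little impurity takes part of the catalyst at once / the product reacts on with the second partner)

- Overall: J + G -> X, with E as catalyst.
- Constant volume, constant temperature.
- "The second partner" is G.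
- An order is taken over about fifteen percent of the charge, up and down.

I kept a ledger of G, using the mean of the last 3 readings of each run as its closing entry. By the charge, J is the limiting reagent in the red run, but the red X stood at 11.5% of the J charged, with readings nearly flat from 4.4 h. Each X took one G, so that entry is 10.4% of the G charged, and the other column, G not in X, holds 89.6%. I booked that column as G lost by itself or still left in the flask.

If each G has a steady chance of being lost, and a chance of becoming X that goes with E and J, then the G charged drops out of the ratio of the two columns. I call this ratio, share in X over share not in X, the split: 0.116 in red.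

The readings tested this. Teal gave 0.228, a factor 1.97 over red for a factor 2.00 in E, which left no sign of an impurity taking E at once. Grey gave 0.719, a factor 3.15 over teal for a factor 3.00 in J. Blue, with far more G, gave 0.181, lower than teal. I read orders near 1 in E and in J.

For ochre, I scaled the red split by E, a factor 0.575. That gave a first pass of 6.89% of the J charged. Correcting for the mean J left in each flask raised the split to 0.0685, so X came to 7.05% of the J charged.

The forecast gave 7.2%, slightly above mine, with orders 1.03 in E and 1.08 in J, and chose "the second partner is lost by itself". In its words: “That fits G decaying by itself”.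

The flask gave orders of 1.1 in E and 1.1 in J, 7.22% in ochre, and "the second partner is lost by itself".

    E + J + G → X + E (457.2 /M²/h)
    G → Gu (0.3294 /h)

The ochre result closes the ledger at a split of 0.0703. The path from G to Gu is a part of the ochre shortfall, not the reason for it: with that path taken away, X in the same ochre flask comes to 19.8% of the J charged, not 7.22%, which is 14% of what is missing. The split also carries to blue, where the X made came to half of the J charged at 8.04 h. Scaling the ochre split by E and by mean J left gives 0.190, and the blue ledger at that time reads 0.182.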